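The single stereocentre is the side-chain carbon between the ketone carbonyl carbon and the CH2CH2 tether to the benzene ring, and everything rests on disconnecting its C–CH3 bond. Because this carbon is α to a carbonyl and otherwise carries only an unbranched 2-arylethyl group, it is made by methylating the chelated sodium enolate of a 4-arylbutanoyl imide of (R)-4-benzyloxazolidin-2-one; one operation forms the bond and sets R. The precursor is the fully masked arene: carboxyl as 2-(trimethylsilyl)ethyl ester, phenol and allylic alcohol as TIPS ethers, so that a single fluoride step at the end unveils all three after the enone has been built.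

Key step: step 10

Remarks on the chemistry
- Protecting groups: the carboxyl group is carried as its 2-(trimethylsilyl)ethyl (TMSE) ester and both hydroxyls as triisopropylsilyl ethers. A methyl benzoate would have to be saponified at the end beside an epimerisable α-methyl ketone and a base-sensitive γ-hydroxy enone, and a 4-oxidobenzoate saponifies only under forcing conditions. The skeletons of the key-step precursor 16 and product 18 are unchanged.
- The aliphatic ethyl ester is hydrolysed while the phenol is still free (step 7), where the phenoxide shields the aryl ester; silylation follows.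
- Stereochemical check: at the methyl-bearing carbon the ranking is oxygenated carbon (imide C=O, CH2OH, CHO, CHOH, ketone C=O) > CH2CH2Ar > CH3 in every compound from 18 to 26, so the 3R centre set in step 10 is the R centre of the target. The structures and the R assignment were re-derived and found consistent.
- The carbinol carbon made in step 13 forms as both epimers; they converge in step 14.

Step 1
Reactants: 1 4-hydroxy-3-iodobenzoic acid; 2 2-(trimethylsilyl)ethanol
Product: 3 2-(trimethylsilyl)ethyl 4-hydroxy-3-iodobenzoate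
Conditions: PPh3 (1.1 equiv), DIAD (1.1 equiv), THF, 0 → 25 °C
Reagents that add atoms: none
Why: Mitsunobu esterification; the carboxylic acid is far more acidic than the phenol and is therefore the pronucleophile that displaces the alkoxyphosphonium of the primary alcohol, so no phenol protection is needed.

Step 2
Reactants: 3 2-(trimethylsilyl)ethyl 4-hydroxy-3-iodobenzoate; 4 4-ethoxy-4-oxobutylzinc bromide
Product: 5 2-(trimethylsilyl)ethyl 3-(4-ethoxy-4-oxobutyl)-4-hydroxybenzoate
Conditions: Pd(OAc)2 (2 mol%), SPhos (4 mol%), 4 (0.5 M in THF, 2 equiv, slow addition), THF, 25 °C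
Reagents that add atoms: none
Why: Negishi sp2–sp3 cross-coupling; oxidative addition of zerovalent palladium into the Ar–I bond, transmetalation from the primary alkylzinc and fast reductive elimination from the biarylphosphine complex should outpace protonolysis of the zinc reagent by the phenol, and both esters are inert to RZnBr.

Step 3
Reactants: 5 2-(trimethylsilyl)ethyl 3-(4-ethoxy-4-oxobutyl)-4-hydroxybenzoate
Product: 6 2-(trimethylsilyl)ethyl 4-(allyloxy)-3-(4-ethoxy-4-oxobutyl)benzoate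
Conditions: allyl bromide (1.3 equiv), K2CO3 (2 equiv), acetone, 56 °C
Reagents that add atoms: allyl bromide, C=CCBr
Why: Williamson ether synthesis; carbonate deprotonates the acidic phenol and the phenoxide displaces the allylic bromide, leaving both esters untouched.

Step 4
Reactants: 6 2-(trimethylsilyl)ethyl 4-(allyloxy)-3-(4-ethoxy-4-oxobutyl)benzoate
Product: 7 2-(trimethylsilyl)ethyl 3-allyl-5-(4-ethoxy-4-oxobutyl)-4-hydroxybenzoate
Conditions: 1,2-dichlorobenzene, 185 °C (sealed tube)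
Reagents that add atoms: none
Why: Aromatic Claisen rearrangement; the [3,3] shift can only deliver the allyl group to the one free ortho carbon, since the other ortho carbon bears the butanoate chain and the para carbon the ester, and tautomerisation restores the phenol.

Step 5
Reactants: 7 2-(trimethylsilyl)ethyl 3-allyl-5-(4-ethoxy-4-oxobutyl)-4-hydroxybenzoate; 8 methacrolein
Product: 9 2-(trimethylsilyl)ethyl 3-(4-ethoxy-4-oxobutyl)-4-hydroxy-5-[(E)-3-methyl-4-oxobut-2-enyl]benzoate
Conditions: second-generation Hoveyda–Grubbs catalyst (5 mol%), 1,4-benzoquinone (10 mol%), 8 (8 equiv), CH2Cl2, 40 °C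
Reagents that add atoms: none
Why: Olefin cross-metathesis of a terminal alkene with excess methacrolein, which does not homodimerise; the trisubstituted enal should form as the more stable E isomer (CHO trans to CH2Ar), and benzoquinone suppresses allyl-to-propenyl isomerisation by ruthenium hydrides.

Step 6
Reactants: 9 2-(trimethylsilyl)ethyl 3-(4-ethoxy-4-oxobutyl)-4-hydroxy-5-[(E)-3-methyl-4-oxobut-2-enyl]benzoate
Product: 10 2-(trimethylsilyl)ethyl 3-(4-ethoxy-4-oxobutyl)-4-hydroxy-5-[(E)-4-hydroxy-3-methylbut-2-enyl]benzoate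
Conditions: NaBH4 (1.0 equiv), CeCl3·7H2O (1.0 equiv), MeOH, −20 °C
Reagents that add atoms: none
Why: Luche 1,2-reduction; the cerium-activated borohydride reduces only the aldehyde carbonyl, so the C=C bond, its E geometry and both esters are kept, and the weakly acidic medium keeps the phenol from adding to the enal.

Step 7
Reactants: 10 2-(trimethylsilyl)ethyl 3-(4-ethoxy-4-oxobutyl)-4-hydroxy-5-[(E)-4-hydroxy-3-methylbut-2-enyl]benzoate
Product: 11 4-[2-hydroxy-3-[(E)-4-hydroxy-3-methylbut-2-enyl]-5-[[2-(trimethylsilyl)ethoxy]carbonyl]phenyl]butanoic acid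
Conditions: LiOH·H2O (4 equiv), THF/H2O (3:1), 0 → 25 °C; then 1 M HCl to pH 3, 0 °C
Reagents that add atoms: lithium hydroxide monohydrate (source of the hydroxide oxygen), [Li+].[OH-].O
Why: Chemoselective saponification; hydroxide attacks the unhindered aliphatic ethyl ester, while the aryl ester is conjugated to the para phenoxide formed under the conditions and is strongly deactivated towards addition.

Step 8
Reactants: 11 4-[2-hydroxy-3-[(E)-4-hydroxy-3-methylbut-2-enyl]-5-[[2-(trimethylsilyl)ethoxy]carbonyl]phenyl]butanoic acid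
Product: 13 4-[3-[(E)-3-methyl-4-(triisopropylsilyloxy)but-2-enyl]-2-(triisopropylsilyloxy)-5-[[2-(trimethylsilyl)ethoxy]carbonyl]phenyl]butanoic acid, via triisopropylsilyl ester 12 (not isolated)
Conditions: TIPSOTf (3.3 equiv), 2,6-lutidine (5 equiv), CH2Cl2, 0 → 25 °C; then K2CO3, MeOH/THF/H2O, 25 °C; work-up at pH 4
Reagents that add atoms: triisopropylsilyl trifluoromethanesulfonate, CC(C)[Si](OS(=O)(=O)C(F)(F)F)(C(C)C)C(C)C
Why: Silylation with a silyl triflate followed by selective solvolysis of the silyl ester; the triflate caps the hindered phenol, the primary alcohol and the acid, and mild carbonate cleaves only the labile acyl–O–Si linkage while the shielded aryl and the alkyl TIPS ethers remain.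

Step 9
Reactants: 13 4-[3-[(E)-3-methyl-4-(triisopropylsilyloxy)but-2-enyl]-2-(triisopropylsilyloxy)-5-[[2-(trimethylsilyl)ethoxy]carbonyl]phenyl]butanoic acid; 14 (R)-4-benzyloxazolidin-2-one
Product: 16 2-(trimethylsilyl)ethyl 3-[4-[(4R)-4-benzyl-2-oxooxazolidin-3-yl]-4-oxobutyl]-5-[(E)-3-methyl-4-(triisopropylsilyloxy)but-2-enyl]-4-(triisopropylsilyloxy)benzoate, via mixed pivalic anhydride 15 (not isolated)
Conditions: t-BuCOCl (1.1 equiv), Et3N (2.5 equiv), THF, −20 °C; then 14 (1.1 equiv), LiCl (1.2 equiv), −20 → 25 °C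
Reagents that add atoms: none
Why: N-Acylation of an oxazolidinone through a mixed anhydride (LiCl/Et3N variant); the lithium-activated oxazolidinone attacks the less hindered carbonyl of the anhydride, and no strong base touches the aryl ester or silyl ethers.

Step 10
Reactants: 16 2-(trimethylsilyl)ethyl 3-[4-[(4R)-4-benzyl-2-oxooxazolidin-3-yl]-4-oxobutyl]-5-[(E)-3-methyl-4-(triisopropylsilyloxy)but-2-enyl]-4-(triisopropylsilyloxy)benzoate
Product: 18 2-(trimethylsilyl)ethyl 3-[(3R)-4-[(4R)-4-benzyl-2-oxooxazolidin-3-yl]-3-methyl-4-oxobutyl]-5-[(E)-3-methyl-4-(triisopropylsilyloxy)but-2-enyl]-4-(triisopropylsilyloxy)benzoate, via sodium Z-enolate 17 (not isolated)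
Conditions: NaN(SiMe3)2 (1.1 equiv), THF, −78 °C; MeI (5 equiv), −78 → −40 °C; chromatography on silica gel
Reagents that add atoms: iodomethane, CI
Why: NaN(SiMe3)2 removes a proton from C2 of the butanoyl chain, the only acidic C–H (the aryl ester has no α-hydrogen and the silyl ethers do not react with the hindered amide), and allylic strain gives the Z enolate 17, held planar by sodium bridging the enolate oxygen and the ring carbonyl oxygen. Iodomethane then reacts by SN2 at the enolate carbon from the face opposite the C4 benzyl group; this is the Evans oxazolidinone enolate alkylation. No ring is closed. The new stereocentre is controlled by the (4R)-benzyl group: with CH2CH2Ar already on the enolate carbon, entry of CH3 anti to benzyl gives 3R (C=O > CH2CH2Ar > CH3), the configuration of the target. The step needs facial selectivity, which the rigid chelate secures, and low temperature to keep the enolate from fragmenting to a ketene; the minor 3S diastereomer should be separable on silica before the auxiliary is removed.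

Step 11
Reactants: 18 2-(trimethylsilyl)ethyl 3-[(3R)-4-[(4R)-4-benzyl-2-oxooxazolidin-3-yl]-3-methyl-4-oxobutyl]-5-[(E)-3-methyl-4-(triisopropylsilyloxy)but-2-enyl]-4-(triisopropylsilyloxy)benzoate
Product: 19 2-(trimethylsilyl)ethyl 3-[(3R)-4-hydroxy-3-methylbutyl]-5-[(E)-3-methyl-4-(triisopropylsilyloxy)but-2-enyl]-4-(triisopropylsilyloxy)benzoate
Conditions: LiBH4 (2 equiv), THF, 0 °C
Reagents that add atoms: none
Why: Reductive cleavage of an N-acyloxazolidinone; hydride attacks the activated exocyclic imide carbonyl much faster than the electron-rich, hindered aryl ester at 0 °C, the auxiliary is released for recovery and the stereocentre is not enolised.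

Step 12
Reactants: 19 2-(trimethylsilyl)ethyl 3-[(3R)-4-hydroxy-3-methylbutyl]-5-[(E)-3-methyl-4-(triisopropylsilyloxy)but-2-enyl]-4-(triisopropylsilyloxy)benzoate
Product: 20 2-(trimethylsilyl)ethyl 3-[(3R)-3-methyl-4-oxobutyl]-5-[(E)-3-methyl-4-(triisopropylsilyloxy)but-2-enyl]-4-(triisopropylsilyloxy)benzoate
Conditions: Dess–Martin periodinane (1.3 equiv), NaHCO3, CH2Cl2, 0 → 25 °C; used crude
Reagents that add atoms: none
Why: Dess–Martin oxidation; the buffered, non-basic oxidant should convert the primary alcohol to the α-branched aldehyde without epimerisation and without touching alkene, silyl ethers or ester.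

Step 13
Reactants: 20 2-(trimethylsilyl)ethyl 3-[(3R)-3-methyl-4-oxobutyl]-5-[(E)-3-methyl-4-(triisopropylsilyloxy)but-2-enyl]-4-(triisopropylsilyloxy)benzoate; 21 2-methyl-2-(trimethylsilyloxy)but-3-yne
Product: 24 2-(trimethylsilyl)ethyl 3-[(3R,5E)-4-hydroxy-3,7-dimethyl-7-(trimethylsilyloxy)oct-5-enyl]-5-[(E)-3-methyl-4-(triisopropylsilyloxy)but-2-enyl]-4-(triisopropylsilyloxy)benzoate (both C4 epimers), via alkenylzirconocene chloride 22 (not isolated), via alkenyl(methyl)zinc 23 (not isolated)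
Conditions: 21 (2 equiv), Cp2Zr(H)Cl (2 equiv), CH2Cl2, 25 °C; Me2Zn (2 equiv, toluene), −65 °C; then 20, 0 °C; aq. NH4Cl
Reagents that add atoms: none
Why: Hydrozirconation, zirconium-to-zinc transmetalation and aldehyde addition (Wipf protocol); syn addition of Zr–H to the terminal alkyne fixes the E alkenyl geometry, and the alkenylzinc adds to the aldehyde but not to the aryl ester, while the configuration of the new carbinol is irrelevant.

Step 14
Reactants: 24 2-(trimethylsilyl)ethyl 3-[(3R,5E)-4-hydroxy-3,7-dimethyl-7-(trimethylsilyloxy)oct-5-enyl]-5-[(E)-3-methyl-4-(triisopropylsilyloxy)but-2-enyl]-4-(triisopropylsilyloxy)benzoate (both C4 epimers)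
Product: 25 2-(trimethylsilyl)ethyl 3-[(3R,5E)-3,7-dimethyl-4-oxo-7-(trimethylsilyloxy)oct-5-enyl]-5-[(E)-3-methyl-4-(triisopropylsilyloxy)but-2-enyl]-4-(triisopropylsilyloxy)benzoate
Conditions: Dess–Martin periodinane (1.5 equiv), NaHCO3, CH2Cl2, 0 → 25 °C
Reagents that add atoms: none
Why: Dess–Martin oxidation of a secondary allylic alcohol; both epimers converge on the E enone under buffered conditions that should leave the adjacent methyl-bearing stereocentre and all silyl groups intact.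

Step 15
Reactants: 25 2-(trimethylsilyl)ethyl 3-[(3R,5E)-3,7-dimethyl-4-oxo-7-(trimethylsilyloxy)oct-5-enyl]-5-[(E)-3-methyl-4-(triisopropylsilyloxy)but-2-enyl]-4-(triisopropylsilyloxy)benzoate
Product: 26 4-hydroxy-3-[(3R,5E)-7-hydroxy-3,7-dimethyl-4-oxooct-5-enyl]-5-[(E)-4-hydroxy-3-methylbut-2-enyl]benzoic acid (CNP0120226.1)
Conditions: [(Me2N)3S][Me3SiF2] (TASF, 8 equiv), DMF, 0 → 25 °C; then 0.1 M HCl to pH 3, 0 °C
Reagents that add atoms: none
Why: Fluoride-induced global desilylation; fluoride attacks silicon of the aryl TIPS, alkyl TIPS and TMS ethers and triggers β-elimination of the TMSE ester (ethylene and Me3SiF leave), so phenol, both alcohols and the acid are freed without hydroxide and the α-methyl enone should keep its configuration.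

Compound list
1 | 4-hydroxy-3-iodobenzoic acid | OC(=O)c1ccc(O)c(I)c1 | starting material
2 | 2-(trimethylsilyl)ethanol | C[Si](C)(C)CCO | starting material
3 | 2-(trimethylsilyl)ethyl 4-hydroxy-3-iodobenzoate | C[Si](C)(C)CCOC(=O)c1ccc(O)c(I)c1 | intermediate
4 | 4-ethoxy-4-oxobutylzinc bromide | CCOC(=O)CCC[Zn]Br | starting material
5 | 2-(trimethylsilyl)ethyl 3-(4-ethoxy-4-oxobutyl)-4-hydroxybenzoate | C[Si](C)(C)CCOC(=O)c1ccc(O)c(CCCC(=O)OCC)c1 | intermediate
6 | 2-(trimethylsilyl)ethyl 4-(allyloxy)-3-(4-ethoxy-4-oxobutyl)benzoate | C[Si](C)(C)CCOC(=O)c1ccc(OCC=C)c(CCCC(=O)OCC)c1 | intermediate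
7 | 2-(trimethylsilyl)ethyl 3-allyl-5-(4-ethoxy-4-oxobutyl)-4-hydroxybenzoate | C[Si](C)(C)CCOC(=O)c1cc(CC=C)c(O)c(CCCC(=O)OCC)c1 | intermediate
8 | methacrolein | CC(=C)C=O | starting material
9 | 2-(trimethylsilyl)ethyl 3-(4-ethoxy-4-oxobutyl)-4-hydroxy-5-[(E)-3-methyl-4-oxobut-2-enyl]benzoate | C[Si](C)(C)CCOC(=O)c1cc(C/C=C(\C)C=O)c(O)c(CCCC(=O)OCC)c1 | intermediate
10 | 2-(trimethylsilyl)ethyl 3-(4-ethoxy-4-oxobutyl)-4-hydroxy-5-[(E)-4-hydroxy-3-methylbut-2-enyl]benzoate | C[Si](C)(C)CCOC(=O)c1cc(C/C=C(\C)CO)c(O)c(CCCC(=O)OCC)c1 | intermediate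
11 | 4-[2-hydroxy-3-[(E)-4-hydroxy-3-methylbut-2-enyl]-5-[[2-(trimethylsilyl)ethoxy]carbonyl]phenyl]butanoic acid | C[Si](C)(C)CCOC(=O)c1cc(C/C=C(\C)CO)c(O)c(CCCC(=O)O)c1 | intermediate
12 | triisopropylsilyl 4-[3-[(E)-3-methyl-4-(triisopropylsilyloxy)but-2-enyl]-2-(triisopropylsilyloxy)-5-[[2-(trimethylsilyl)ethoxy]carbonyl]phenyl]butanoate | C[Si](C)(C)CCOC(=O)c1cc(C/C=C(\C)CO[Si](C(C)C)(C(C)C)C(C)C)c(O[Si](C(C)C)(C(C)C)C(C)C)c(CCCC(=O)O[Si](C(C)C)(C(C)C)C(C)C)c1 | intermediate
13 | 4-[3-[(E)-3-methyl-4-(triisopropylsilyloxy)but-2-enyl]-2-(triisopropylsilyloxy)-5-[[2-(trimethylsilyl)ethoxy]carbonyl]phenyl]butanoic acid | C[Si](C)(C)CCOC(=O)c1cc(C/C=C(\C)CO[Si](C(C)C)(C(C)C)C(C)C)c(O[Si](C(C)C)(C(C)C)C(C)C)c(CCCC(=O)O)c1 | intermediate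
14 | (R)-4-benzyloxazolidin-2-one | O=C1N[C@H](Cc2ccccc2)CO1 | starting material
15 | mixed anhydride of acid 13 and pivalic acid | C[Si](C)(C)CCOC(=O)c1cc(C/C=C(\C)CO[Si](C(C)C)(C(C)C)C(C)C)c(O[Si](C(C)C)(C(C)C)C(C)C)c(CCCC(=O)OC(=O)C(C)(C)C)c1 | intermediate
16 | 2-(trimethylsilyl)ethyl 3-[4-[(4R)-4-benzyl-2-oxooxazolidin-3-yl]-4-oxobutyl]-5-[(E)-3-methyl-4-(triisopropylsilyloxy)but-2-enyl]-4-(triisopropylsilyloxy)benzoate | C[Si](C)(C)CCOC(=O)c1cc(C/C=C(\C)CO[Si](C(C)C)(C(C)C)C(C)C)c(O[Si](C(C)C)(C(C)C)C(C)C)c(CCCC(=O)N2C(=O)OC[C@H]2Cc2ccccc2)c1 | intermediate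
17 | sodium (Z)-enolate of imide 16 | [Na+].[O-]/C(=C\CCc1cc(C(=O)OCC[Si](C)(C)C)cc(C/C=C(\C)CO[Si](C(C)C)(C(C)C)C(C)C)c1O[Si](C(C)C)(C(C)C)C(C)C)N1C(=O)OC[C@H]1Cc1ccccc1 | intermediate
18 | 2-(trimethylsilyl)ethyl 3-[(3R)-4-[(4R)-4-benzyl-2-oxooxazolidin-3-yl]-3-methyl-4-oxobutyl]-5-[(E)-3-methyl-4-(triisopropylsilyloxy)but-2-enyl]-4-(triisopropylsilyloxy)benzoate | C[Si](C)(C)CCOC(=O)c1cc(C/C=C(\C)CO[Si](C(C)C)(C(C)C)C(C)C)c(O[Si](C(C)C)(C(C)C)C(C)C)c(CC[C@@H](C)C(=O)N2C(=O)OC[C@H]2Cc2ccccc2)c1 | intermediate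
19 | 2-(trimethylsilyl)ethyl 3-[(3R)-4-hydroxy-3-methylbutyl]-5-[(E)-3-methyl-4-(triisopropylsilyloxy)but-2-enyl]-4-(triisopropylsilyloxy)benzoate | C[Si](C)(C)CCOC(=O)c1cc(C/C=C(\C)CO[Si](C(C)C)(C(C)C)C(C)C)c(O[Si](C(C)C)(C(C)C)C(C)C)c(CC[C@@H](C)CO)c1 | intermediate
20 | 2-(trimethylsilyl)ethyl 3-[(3R)-3-methyl-4-oxobutyl]-5-[(E)-3-methyl-4-(triisopropylsilyloxy)but-2-enyl]-4-(triisopropylsilyloxy)benzoate | C[Si](C)(C)CCOC(=O)c1cc(C/C=C(\C)CO[Si](C(C)C)(C(C)C)C(C)C)c(O[Si](C(C)C)(C(C)C)C(C)C)c(CC[C@@H](C)C=O)c1 | intermediate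
21 | 2-methyl-2-(trimethylsilyloxy)but-3-yne | C#CC(C)(C)O[Si](C)(C)C | starting material
22 | chloro[(E)-3-methyl-3-(trimethylsilyloxy)but-1-enyl]zirconocene | C[Si](C)(C)OC(C)(C)/C=C/[Zr](Cl)(C1C=CC=C1)C1C=CC=C1 | intermediate
23 | methyl[(E)-3-methyl-3-(trimethylsilyloxy)but-1-enyl]zinc | C[Zn]/C=C/C(C)(C)O[Si](C)(C)C | intermediate
24 | 2-(trimethylsilyl)ethyl 3-[(3R,5E)-4-hydroxy-3,7-dimethyl-7-(trimethylsilyloxy)oct-5-enyl]-5-[(E)-3-methyl-4-(triisopropylsilyloxy)but-2-enyl]-4-(triisopropylsilyloxy)benzoate (both C4 epimers) | C[Si](C)(C)CCOC(=O)c1cc(C/C=C(\C)CO[Si](C(C)C)(C(C)C)C(C)C)c(O[Si](C(C)C)(C(C)C)C(C)C)c(CC[C@@H](C)C(O)/C=C/C(C)(C)O[Si](C)(C)C)c1 | intermediate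
25 | 2-(trimethylsilyl)ethyl 3-[(3R,5E)-3,7-dimethyl-4-oxo-7-(trimethylsilyloxy)oct-5-enyl]-5-[(E)-3-methyl-4-(triisopropylsilyloxy)but-2-enyl]-4-(triisopropylsilyloxy)benzoate | C[Si](C)(C)CCOC(=O)c1cc(C/C=C(\C)CO[Si](C(C)C)(C(C)C)C(C)C)c(O[Si](C(C)C)(C(C)C)C(C)C)c(CC[C@@H](C)C(=O)/C=C/C(C)(C)O[Si](C)(C)C)c1 | intermediate
26 | 4-hydroxy-3-[(3R,5E)-7-hydroxy-3,7-dimethyl-4-oxooct-5-enyl]-5-[(E)-4-hydroxy-3-methylbut-2-enyl]benzoic acid (CNP0120226.1) | OC(=O)c1cc(C/C=C(\C)CO)c(O)c(CC[C@@H](C)C(=O)/C=C/C(C)(C)O)c1 | target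

Total step count: 15. Longest linear sequence: 15 steps (1 → 26); 2, 4, 8, 14 and 21 are purchased.

Steps most likely to fail

1. Step 10 (enolate methylation). The small electrophile may discriminate poorly between the enolate faces, enolisation may be incomplete, or the enolate may fragment to a ketene on warming. The fallback takes the stereocentre from the chiral pool instead of making it; it sets out from 3 and returns at 19.
 - The known alkene (2R)-1-[(4-methoxybenzyl)oxy]-2-methylbut-3-ene F1 is taken as an input; its literature route starts from methyl (S)-3-hydroxy-2-methylpropanoate.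
 - Hydroboration with 9-BBN-H (THF, 25 °C) gives the B-alkylborane F2.
 - B-alkyl Suzuki–Miyaura coupling with iodophenol 3 (PdCl2(dppf), K3PO4, THF/DMF/H2O, 50 °C) gives the phenol F3.
 - The chemistry of steps 3 to 6 then gives the allyl ether F4, the 2-allylphenol F5, the enal F6 and the allylic alcohol F7.
 - TIPSOTf/2,6-lutidine gives the bis-TIPS ether F8.
 - DDQ (CH2Cl2/pH 7 buffer, 0 °C) removes the 4-methoxybenzyl group and gives 19; steps 7 and 9 to 11 fall away.

2. Step 15 (global fluoride deprotection). Basic fluoride may epimerise the carbon next to the ketone or add to the enone, and β-elimination of the TMSE ester may become sluggish once the phenoxide has formed. The fallback moves ester cleavage in front of ketone formation so that base never meets the enone; it sets out from 24 and returns at 26.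
 - KOH (MeOH/H2O, 60 °C) saponifies the TMSE ester and strips the aryl TIPS and TMS ethers while the alkyl TIPS ether stays, giving the hydroxy acid F9.
 - MnO2 (acetone, 25 °C) oxidises its only free allylic alcohol, the secondary one, to the enone acid F10.
 - HF·pyridine (THF/pyridine, 0 → 25 °C) removes the last TIPS group under non-basic conditions and gives 26.

3. Step 5 (cross-metathesis). Ruthenium hydrides may isomerise the allyl group into conjugation with the ring, the free phenol may slow catalyst turnover, or the electron-poor partner may react incompletely. The fallback builds the enal without metathesis; it sets out from 7 and returns at 9.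
 - K2OsO4·2H2O (cat.)/NaIO4 with 2,6-lutidine in dioxane/H2O cleaves the terminal alkene to the arylacetaldehyde, which closes onto the phenol as the lactol F11.
 - Heating with Ph3P=C(CH3)CHO (toluene, 80 °C) opens the lactol and should give the E enal 9 by a stabilised-ylide Wittig reaction.

Further compounds
F1 | step 10 | (2R)-1-[(4-methoxybenzyl)oxy]-2-methylbut-3-ene | C=C[C@@H](C)COCc1ccc(OC)cc1
F2 | step 10 | 9-[(3R)-4-[(4-methoxybenzyl)oxy]-3-methylbutyl]-9-borabicyclo[3.3.1]nonane | B1(CC[C@@H](C)COCc2ccc(OC)cc2)C2CCCC1CCC2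
F3 | step 10 | 2-(trimethylsilyl)ethyl 4-hydroxy-3-[(3R)-4-[(4-methoxybenzyl)oxy]-3-methylbutyl]benzoate | C[Si](C)(C)CCOC(=O)c1ccc(O)c(CC[C@@H](C)COCc2ccc(OC)cc2)c1
F4 | step 10 | 2-(trimethylsilyl)ethyl 4-(allyloxy)-3-[(3R)-4-[(4-methoxybenzyl)oxy]-3-methylbutyl]benzoate | C[Si](C)(C)CCOC(=O)c1ccc(OCC=C)c(CC[C@@H](C)COCc2ccc(OC)cc2)c1
F5 | step 10 | 2-(trimethylsilyl)ethyl 3-allyl-4-hydroxy-5-[(3R)-4-[(4-methoxybenzyl)oxy]-3-methylbutyl]benzoate | C[Si](C)(C)CCOC(=O)c1cc(CC=C)c(O)c(CC[C@@H](C)COCc2ccc(OC)cc2)c1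
F6 | step 10 | 2-(trimethylsilyl)ethyl 4-hydroxy-3-[(3R)-4-[(4-methoxybenzyl)oxy]-3-methylbutyl]-5-[(E)-3-methyl-4-oxobut-2-enyl]benzoate | C[Si](C)(C)CCOC(=O)c1cc(C/C=C(\C)C=O)c(O)c(CC[C@@H](C)COCc2ccc(OC)cc2)c1
F7 | step 10 | 2-(trimethylsilyl)ethyl 4-hydroxy-3-[(E)-4-hydroxy-3-methylbut-2-enyl]-5-[(3R)-4-[(4-methoxybenzyl)oxy]-3-methylbutyl]benzoate | C[Si](C)(C)CCOC(=O)c1cc(C/C=C(\C)CO)c(O)c(CC[C@@H](C)COCc2ccc(OC)cc2)c1
F8 | step 10 | 2-(trimethylsilyl)ethyl 3-[(3R)-4-[(4-methoxybenzyl)oxy]-3-methylbutyl]-5-[(E)-3-methyl-4-(triisopropylsilyloxy)but-2-enyl]-4-(triisopropylsilyloxy)benzoate | C[Si](C)(C)CCOC(=O)c1cc(C/C=C(\C)CO[Si](C(C)C)(C(C)C)C(C)C)c(O[Si](C(C)C)(C(C)C)C(C)C)c(CC[C@@H](C)COCc2ccc(OC)cc2)c1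
F9 | step 15 | 4-hydroxy-3-[(3R,5E)-4,7-dihydroxy-3,7-dimethyloct-5-enyl]-5-[(E)-3-methyl-4-(triisopropylsilyloxy)but-2-enyl]benzoic acid (both C4 epimers) | OC(=O)c1cc(C/C=C(\C)CO[Si](C(C)C)(C(C)C)C(C)C)c(O)c(CC[C@@H](C)C(O)/C=C/C(C)(C)O)c1
F10 | step 15 | 4-hydroxy-3-[(3R,5E)-7-hydroxy-3,7-dimethyl-4-oxooct-5-enyl]-5-[(E)-3-methyl-4-(triisopropylsilyloxy)but-2-enyl]benzoic acid | OC(=O)c1cc(C/C=C(\C)CO[Si](C(C)C)(C(C)C)C(C)C)c(O)c(CC[C@@H](C)C(=O)/C=C/C(C)(C)O)c1
F11 | step 5 | 2-(trimethylsilyl)ethyl 7-(4-ethoxy-4-oxobutyl)-2-hydroxy-2,3-dihydro-1-benzofuran-5-carboxylate | CCOC(=O)CCCc1cc(C(=O)OCC[Si](C)(C)C)cc2CC(O)Oc12
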